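**Retrosynthetic overview**
1. Target 16 ⇐ acetylation and C6‑OH‑directed epoxidation of the ten‑membered (1(10)E,4E)‑dienol 14; the oxirane is the last ring formed.
2. The ten‑membered carbocycle (first ring formed) ⇐ C6–C7 bond by a chiral‑phosphoric‑acid‑catalysed intramolecular allylboration of the acyclic boronate–enal 11, which sets C6 and C7.
3. 11 ⇐ (R)‑4‑angeloyloxy‑(2E,6E)‑farnesal 8 by terminal (E)‑selective allylic oxidation, carbonate formation and borylation.
4. 8 ⇐ (E)‑geranylacetone 1 (13 of the 15 skeletal carbons, correct E‑alkene) + C2 ylide 4 + angelic acid 6; C3 is set first by proline‑catalysed α‑aminoxylation.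

Assumption: the target is taken exactly as drawn; positions are quoted in germacrane numbering (C1=C10 ring alkene, C3 angelate, C4–C5 oxirane, C6 acetate, C7 isopropyl; target = 3R,4R,5R,6S,7S), and 1, 4 and 6 are bought as single isomers.

**Step 1**
Reactants: 1 (5E)-6,10-dimethylundeca-5,9-dien-2-one ((E)-geranylacetone)
Product: 3 (3R,5E)-3-hydroxy-6,10-dimethylundeca-5,9-dien-2-one, via aminooxy ketone 2 (not isolated)
Conditions: 1 (2.5 equiv), L-proline (20 mol%), PhNO (1.0 equiv, syringe pump, 6 h), DMF, 0 °C; then CuSO4·5H2O (30 mol%), MeOH, 0 → 23 °C; excess 1 recovered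
Reagents that add atoms: nitrosobenzene, O=Nc1ccccc1
Why: Proline enamine catalysis (α‑aminoxylation, O‑selective nitroso aldol): the more substituted enamine forms at C3, the carboxylic acid of L‑proline delivers PhN=O to one face to give the (3R)‑aminooxy ketone (same sense as with cyclohexanone and 2‑butanone), and catalytic CuSO4 then cleaves the N–O bond without touching the stereocentre.

**Step 2**
Reactants: 3 (3R,5E)-3-hydroxy-6,10-dimethylundeca-5,9-dien-2-one, 4 (triphenylphosphoranylidene)acetaldehyde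
Product: 5 (2E,4R,6E)-4-hydroxy-3,7,11-trimethyldodeca-2,6,10-trienal
Conditions: 4 (1.5 equiv), toluene, 80 °C, 16 h
Reagents that add atoms: none
Why: Wittig olefination with a stabilised ylide: the α‑hydroxy ketone is activated enough to react, the aldehyde is placed trans to the bulky carbinol carbon (2E), and any 2Z isomer removes itself by closing to a lactol that dehydrates to a furan.

**Step 3**
Reactants: 5 (2E,4R,6E)-4-hydroxy-3,7,11-trimethyldodeca-2,6,10-trienal, 6 angelic acid ((2Z)-2-methylbut-2-enoic acid)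
Product: 8 (2E,4R,6E)-3,7,11-trimethyl-1-oxododeca-2,6,10-trien-4-yl (2Z)-2-methylbut-2-enoate, via mixed anhydride 7 (not isolated)
Conditions: 6 (2 equiv), 2,4,6-trichlorobenzoyl chloride (2 equiv), Et3N (4 equiv), toluene, 23 °C, 2 h; then 5, 60 °C, no DMAP
Reagents that add atoms: none
Why: Mixed‑anhydride (Yamaguchi‑type) esterification without a nucleophilic catalyst, the established way to install an angelate without Z‑to‑E leakage to the tiglate; the carbinol C–O bond is not broken, so C3 stays R.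

**Step 4**
Reactants: 8 (2E,4R,6E)-3,7,11-trimethyl-1-oxododeca-2,6,10-trien-4-yl (2Z)-2-methylbut-2-enoate
Product: 9 (2E,4R,6E,10E)-12-hydroxy-3,7,11-trimethyl-1-oxododeca-2,6,10-trien-4-yl (2Z)-2-methylbut-2-enoate
Conditions: SeO2 (0.3 equiv), tBuOOH (3 equiv, decane), salicylic acid (0.1 equiv), CH2Cl2, 23 °C, stopped near 60% conversion; 8 recycled
Reagents that add atoms: tert-butyl hydroperoxide, CC(C)(C)OO (oxygen relayed by catalytic SeO2)
Why: SeO2‑catalysed allylic hydroxylation (ene reaction then [2,3]‑sigmatropic shift) goes to the most electron‑rich, least hindered alkene, the terminal isopropylidene, and only to its (E)‑methyl group, as in the 12‑hydroxylation of farnesyl esters; the enal and angelate alkenes are electron‑poor, and the (10E) geometry fixed here later decides the C6/C7 relationship.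

**Step 5**
Reactants: 9 (2E,4R,6E,10E)-12-hydroxy-3,7,11-trimethyl-1-oxododeca-2,6,10-trien-4-yl (2Z)-2-methylbut-2-enoate
Product: 10 (2E,4R,6E,10E)-12-[(methoxycarbonyl)oxy]-3,7,11-trimethyl-1-oxododeca-2,6,10-trien-4-yl (2Z)-2-methylbut-2-enoate
Conditions: ClCO2Me (1.5 equiv), pyridine (3 equiv), CH2Cl2, 0 °C
Reagents that add atoms: methyl chloroformate, COC(=O)Cl
Why: Chloroformate acylation of the primary allylic alcohol gives a leaving group that also releases the methoxide needed to activate the diboron in the next step; no stereocentre is involved.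

**Step 6**
Reactants: 10 (2E,4R,6E,10E)-12-[(methoxycarbonyl)oxy]-3,7,11-trimethyl-1-oxododeca-2,6,10-trien-4-yl (2Z)-2-methylbut-2-enoate
Product: 11 (2E,4R,6E,10E)-3,7,11-trimethyl-1-oxo-12-(4,4,5,5-tetramethyl-1,3,2-dioxaborolan-2-yl)dodeca-2,6,10-trien-4-yl (2Z)-2-methylbut-2-enoate
Conditions: Pd2(dba)3 (2.5 mol%), B2pin2 (1.2 equiv), THF, 23 °C, 3 h; short Et3N‑washed silica plug, used at once
Reagents that add atoms: bis(pinacolato)diboron, CC1(C)OB(OC1(C)C)B1OC(C)(C)C(C)(C)O1
Why: Miyaura‑type borylation of an allylic carbonate: zerovalent palladium ionises the carbonate to the syn π‑allyl complex, the liberated methoxide activates B2pin2, and boron is delivered to the unhindered terminus to give the linear (E)‑allylboronate under base‑free conditions that spare the enal and both esters.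

**Step 7**
Reactants: 11 (2E,4R,6E,10E)-3,7,11-trimethyl-1-oxo-12-(4,4,5,5-tetramethyl-1,3,2-dioxaborolan-2-yl)dodeca-2,6,10-trien-4-yl (2Z)-2-methylbut-2-enoate
Product: 13 (1R,2E,4R,5S,8E)-4-hydroxy-2,8-dimethyl-5-(prop-1-en-2-yl)cyclodeca-2,8-dien-1-yl (2Z)-2-methylbut-2-enoate, via pinacol borate 12 (not isolated)
Conditions: (S)-TRIP [(S)-3,3′-bis(2,4,6-triisopropylphenyl)-1,1′-binaphthyl-2,2′-diyl hydrogen phosphate] (20 mol%, 2 mM in toluene), 4 Å MS, 0 °C; 11 added by syringe pump over 20 h (10 mM final); aq NaHCO3 work-up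
Reagents that add atoms: none
Why: Proposed new method: a chiral‑phosphoric‑acid‑catalysed macrocyclising allylboration, in which the acid hydrogen‑bonds to the pseudo‑axial pinacol oxygen (raising boron Lewis acidity) while its phosphoryl oxygen holds the formyl C–H, so the ten‑membered ring closes through a catalyst‑bound Zimmerman–Traxler chair with the aldehyde chain and the (E)‑γ‑substituent C8 both pseudo‑equatorial (C6/C7 anti) and the (S)‑catalyst exposing the Si face of the enal (target geometry at C6 and C7, expected to be matched with the substrate bias from 1,2‑allylic strain at C3); slow addition keeps free 11 low so that ring closure beats oligomerisation and the uncatalysed background is negligible at this dilution; the closest known reactions are the intermolecular phosphoric‑acid‑catalysed allyl‑ and crotylboration of aldehydes with pinacol boronates and the palladium/zinc allylation that closes the germacrane ring of a chloro‑epoxy‑farnesal, the new elements being the intramolecular setting, the ring size and the β,β‑disubstituted enal acceptor.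

**Step 8**
Reactants: 13 (1R,2E,4R,5S,8E)-4-hydroxy-2,8-dimethyl-5-(prop-1-en-2-yl)cyclodeca-2,8-dien-1-yl (2Z)-2-methylbut-2-enoate
Product: 14 (1R,2E,4S,5S,8E)-4-hydroxy-2,8-dimethyl-5-(propan-2-yl)cyclodeca-2,8-dien-1-yl (2Z)-2-methylbut-2-enoate
Conditions: H2 (1 atm), RhCl(PPh3)3 (5 mol%), benzene, 23 °C
Reagents that add atoms: none
Why: Chemoselective homogeneous hydrogenation: RhCl(PPh3)3 reduces the unhindered 1,1‑disubstituted isopropenyl alkene far faster than the trisubstituted ring alkenes or the conjugated angelate, and no stereocentre is created (the carbinol label changes from R to S only because the CIP ranking of its carbon neighbours changes).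

**Step 9**
Reactants: 14 (1R,2E,4S,5S,8E)-4-hydroxy-2,8-dimethyl-5-(propan-2-yl)cyclodeca-2,8-dien-1-yl (2Z)-2-methylbut-2-enoate
Product: 15 (1R,2R,4E,8S,9S,10R)-9-hydroxy-1,5-dimethyl-8-(propan-2-yl)-11-oxabicyclo[8.1.0]undec-4-en-2-yl (2Z)-2-methylbut-2-enoate
Conditions: VO(acac)2 (5 mol%), tBuOOH (1.3 equiv, decane), 2,6-lutidine (0.2 equiv), CH2Cl2, 0 °C
Reagents that add atoms: tert-butyl hydroperoxide, CC(C)(C)OO
Why: Hydroxyl‑directed vanadium‑catalysed epoxidation: the C6 vanadate ester delivers oxygen only to the adjacent C4=C5 alkene (the isolated C1=C10 alkene and the angelate are far slower), and because 1,3‑allylic strain with the cis C4 methyl keeps H6 in the alkene plane and puts the C6 oxygen on the outer face of the ring, oxygen arrives on that face to give the threo (4R,5R) trans‑epoxide.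

**Step 10**
Reactants: 15 (1R,2R,4E,8S,9S,10R)-9-hydroxy-1,5-dimethyl-8-(propan-2-yl)-11-oxabicyclo[8.1.0]undec-4-en-2-yl (2Z)-2-methylbut-2-enoate
Product: 16 (1R,2R,4E,8S,9S,10R)-9-(acetyloxy)-1,5-dimethyl-8-(propan-2-yl)-11-oxabicyclo[8.1.0]undec-4-en-2-yl (2Z)-2-methylbut-2-enoate
Conditions: Ac2O (3 equiv), pyridine, DMAP (10 mol%), CH2Cl2, 0 → 23 °C
Reagents that add atoms: acetic anhydride, CC(=O)OC(C)=O
Why: DMAP‑catalysed acetylation of the one remaining secondary alcohol under non‑acidic conditions that leave the acid‑sensitive epoxy‑alkene and the angelate alone, giving the target.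

**Compound list**
1 | (5E)-6,10-dimethylundeca-5,9-dien-2-one ((E)-geranylacetone) | CC(=O)CC/C=C(\C)CCC=C(C)C | starting material
2 | (3R,5E)-3-(anilinooxy)-6,10-dimethylundeca-5,9-dien-2-one | CC(=O)[C@H](ONc1ccccc1)C/C=C(\C)CCC=C(C)C | intermediate
3 | (3R,5E)-3-hydroxy-6,10-dimethylundeca-5,9-dien-2-one | CC(=O)[C@H](O)C/C=C(\C)CCC=C(C)C | intermediate
4 | (triphenylphosphoranylidene)acetaldehyde | O=CC=P(c1ccccc1)(c1ccccc1)c1ccccc1 | starting material
5 | (2E,4R,6E)-4-hydroxy-3,7,11-trimethyldodeca-2,6,10-trienal | O=C/C=C(\C)[C@H](O)C/C=C(\C)CCC=C(C)C | intermediate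
6 | angelic acid, (2Z)-2-methylbut-2-enoic acid | C/C=C(/C)C(=O)O | starting material
7 | (2Z)-2-methylbut-2-enoic 2,4,6-trichlorobenzoic anhydride | C/C=C(/C)C(=O)OC(=O)c1c(Cl)cc(Cl)cc1Cl | intermediate
8 | (2E,4R,6E)-3,7,11-trimethyl-1-oxododeca-2,6,10-trien-4-yl (2Z)-2-methylbut-2-enoate | C/C=C(/C)C(=O)O[C@@H](/C(C)=C/C=O)C/C=C(\C)CCC=C(C)C | intermediate
9 | (2E,4R,6E,10E)-12-hydroxy-3,7,11-trimethyl-1-oxododeca-2,6,10-trien-4-yl (2Z)-2-methylbut-2-enoate | C/C=C(/C)C(=O)O[C@@H](/C(C)=C/C=O)C/C=C(\C)CC/C=C(\C)CO | intermediate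
10 | (2E,4R,6E,10E)-12-[(methoxycarbonyl)oxy]-3,7,11-trimethyl-1-oxododeca-2,6,10-trien-4-yl (2Z)-2-methylbut-2-enoate | C/C=C(/C)C(=O)O[C@@H](/C(C)=C/C=O)C/C=C(\C)CC/C=C(\C)COC(=O)OC | intermediate
11 | (2E,4R,6E,10E)-3,7,11-trimethyl-1-oxo-12-(4,4,5,5-tetramethyl-1,3,2-dioxaborolan-2-yl)dodeca-2,6,10-trien-4-yl (2Z)-2-methylbut-2-enoate | C/C=C(/C)C(=O)O[C@@H](/C(C)=C/C=O)C/C=C(\C)CC/C=C(\C)CB1OC(C)(C)C(C)(C)O1 | intermediate
12 | (1R,2E,4R,5S,8E)-2,8-dimethyl-5-(prop-1-en-2-yl)-4-[(4,4,5,5-tetramethyl-1,3,2-dioxaborolan-2-yl)oxy]cyclodeca-2,8-dien-1-yl (2Z)-2-methylbut-2-enoate | C1C/C(C)=C/C[C@@H](OC(=O)/C(C)=C\C)/C(C)=C/[C@@H](OB2OC(C)(C)C(C)(C)O2)[C@@H]1C(C)=C | intermediate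
13 | (1R,2E,4R,5S,8E)-4-hydroxy-2,8-dimethyl-5-(prop-1-en-2-yl)cyclodeca-2,8-dien-1-yl (2Z)-2-methylbut-2-enoate | C1C/C(C)=C/C[C@@H](OC(=O)/C(C)=C\C)/C(C)=C/[C@@H](O)[C@@H]1C(C)=C | intermediate
14 | (1R,2E,4S,5S,8E)-4-hydroxy-2,8-dimethyl-5-(propan-2-yl)cyclodeca-2,8-dien-1-yl (2Z)-2-methylbut-2-enoate | C1C/C(C)=C/C[C@@H](OC(=O)/C(C)=C\C)/C(C)=C/[C@@H](O)[C@@H]1C(C)C | intermediate
15 | (1R,2R,4E,8S,9S,10R)-9-hydroxy-1,5-dimethyl-8-(propan-2-yl)-11-oxabicyclo[8.1.0]undec-4-en-2-yl (2Z)-2-methylbut-2-enoate | C/C=C(/C)C(=O)O[C@@H]1C/C=C(\C)CC[C@@H](C(C)C)[C@H](O)[C@H]2O[C@@]21C | intermediate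
16 | (1R,2R,4E,8S,9S,10R)-9-(acetyloxy)-1,5-dimethyl-8-(propan-2-yl)-11-oxabicyclo[8.1.0]undec-4-en-2-yl (2Z)-2-methylbut-2-enoate | C/C=C(/C)C(=O)O[C@@H]1C/C=C(\C)CC[C@@H](C(C)C)[C@H](OC(C)=O)[C@H]2O[C@@]21C | target

**Step count and risks**
Total steps: 10. Longest linear sequence: 10 (from 1).

The three steps most likely to fail:

Step 7 (the proposed new ring closure) may give oligomers, a poor C6/C7 ratio or the wrong face; if only the facial sense is reversed, (R)-TRIP is used instead. The fallback sets out from carbonate 10 (step 6 is skipped) and comes back at 13. It is the known palladium/diethylzinc umpolung allylation that has closed a germacrane ring from a chloro‑epoxy‑farnesal: Pd(PPh3)4 (10 mol%), Et2Zn (3 equiv), THF, 23 °C, syringe‑pump addition to 2 mM. Zerovalent palladium ionises the carbonate, ethyl/allyl exchange gives the fluxional ethyl[(2E,6E,9R,10E)-2,6,10-trimethyl-9-{[(2Z)-2-methylbut-2-enoyl]oxy}-12-oxododeca-2,6,10-trien-1-yl]zinc F1, which adds to the aldehyde through a six‑membered chair to give the ethylzinc alkoxide of 13 F2, and NH4Cl work‑up gives 13. Stereocontrol then rests on the substrate alone and diastereomers are separated at 13.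

Step 2 (formyl ylide on a ketone) may be slow, give E/Z mixtures or erode the C3 stereocentre. The fallback sets out from 3 and comes back at 5. The more reactive ethyl (triphenylphosphoranylidene)acetate (toluene, 60 °C) gives ethyl (2E,4R,6E)-4-hydroxy-3,7,11-trimethyldodeca-2,6,10-trienoate F3 (the Z isomer lactonises and is removed). iBu2AlH (CH2Cl2, −78 °C) then gives (2E,4R,6E)-3,7,11-trimethyldodeca-2,6,10-triene-1,4-diol F4. TEMPO (10 mol%)/PhI(OAc)2 (CH2Cl2, 23 °C) oxidises only the primary allylic alcohol to give 5.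

Step 9 (directed epoxidation) may suffer from acid‑induced transannular cyclisation or insufficient face selectivity in the ring. The fallback sets out from 14 and comes back at 15. It replaces metal‑alkoxide direction by hydrogen‑bond direction with a chiral catalyst: an aspartic‑acid‑containing peptide (10 mol%) with H2O2, diisopropylcarbodiimide and DMAP (CH2Cl2, 4 °C) forms a transient peracid that is held by the C6 hydroxyl. This catalyst class is known to epoxidise only the allylic‑alcohol alkene of polyenes such as farnesol, and the peptide enantiomer gives reagent control over the face. No new compound is made (F0).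

**Further compounds**
F1 | step 7 | ethyl[(2E,6E,9R,10E)-2,6,10-trimethyl-9-{[(2Z)-2-methylbut-2-enoyl]oxy}-12-oxododeca-2,6,10-trien-1-yl]zinc | C/C=C(/C)C(=O)O[C@@H](/C(C)=C/C=O)C/C=C(\C)CC/C=C(\C)C[Zn]CC
F2 | step 7 | ethylzinc alkoxide of 13 (O–Zn–Et on the carbinol oxygen) | C1C/C(C)=C/C[C@@H](OC(=O)/C(C)=C\C)/C(C)=C/[C@@H](O[Zn]CC)[C@@H]1C(C)=C
F3 | step 2 | ethyl (2E,4R,6E)-4-hydroxy-3,7,11-trimethyldodeca-2,6,10-trienoate | CCOC(=O)/C=C(\C)[C@H](O)C/C=C(\C)CCC=C(C)C
F4 | step 2 | (2E,4R,6E)-3,7,11-trimethyldodeca-2,6,10-triene-1,4-diol | OC/C=C(\C)[C@H](O)C/C=C(\C)CCC=C(C)C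
F0 | step 9 | none | none
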